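**No direct route.** The protic impurity cannot touch a mole of starting material: in the proposed steps its one partner is dissolved gas. So I keep the books on starting material, the limiting reagent while the gas phase is held, and ask what the impurity's line costs in target.

in all of them: starting material 0.25 M; gas phase 50 mM (held)
- teal: protic impurity 6.7 × 10⁻⁴ M; run made earlier
- green: protic impurity 0.0079 M; run made earlier
- Friday's: protic impurity 8.00 × 10⁻⁴ M; time 80 min
- Tuesday's: protic impurity 0.00150 M; time 80 min
- Sunday's: protic impurity 0.00300 M; time 80 min
- Monday's: protic impurity 0.00600 M; time 80 min
- Thursday's: protic impurity 0.0120 M; time 80 min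

- teal (time / min: target / %): 15.0: 10.3; 30.0: 20.3; 50.0: 31.4; 60.0: 35.4; 80.0: 40.9
- green (time / min: target / %): 8.00: 5.5; 20.0: 13.8; 40.0: 25.2; 60.0: 34.3; 80.0: 41.2

(scatter of a reading: 0.5 percentage points)

- at the start none of the gas is dissolved
- steps that have been proposed: gas phase <-> dissolved gas; dissolved gas + protic impurity -> quenched reagent; target <-> isomer of the product; starting material <-> dormant form; starting material + dissolved gas -> target
- "hardly changes" means that all values lie within two and a half points (for a concentration: within two and a half percent of the largest)

1. amount of target at the end, in percent of the starting material charged for Friday's, Tuesday's, Sunday's, Monday's, Thursday's, in this order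
2. the shape of the row from first to last (falls, then rises / hardly changes / rises, then falls / rises all the way / falls all the way)

**The ledger.** On the teal run, target takes 40.9% of the charge at 80.0 min. The other 59.1% is unread. Teal carries impurity at 0.268% of the charge and green at 3.16%, a difference of 2.89%. At 80.0 min, teal minus green is −0.3 percentage points, inside the scatter, so I go round again with the pair at 60.0 min, which gives 1.1 points. The mean gap is 0.4 points, and as a mean of two differences it carries 0.5 points, the scatter of one reading. That makes 0.138 the toll, the target lost per unit of impurity charged, both as fractions of the charge. As a reading it could stand as high as 0.484, two scatters up.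

**My reckoning.** Friday's and Thursday's differ by 4.48% of the charge in impurity, so I expect 0.62 points between the ends of the row, around 41.0%. Even the high toll gives 2.2 points, less than the band of 2.5 points.

**The forecast.** It gives 41%, 41%, 41%, 41% and 40.9%, so hardly changes, holding that the impurity “only removes a small amount of dissolved gas”. Its fall along the row is smaller than mine.

**The flask.** The row gives 41.6%, 41.6%, 41.5%, 41.5% and 41.3%: hardly changes.

    gas phase ⇌ dissolved gas, rate k1*(csat - [dissolved gas]) (kL = 0.350 min⁻¹)
    dissolved gas + protic impurity → quenched reagent (k = 0.930 L mol⁻¹ min⁻¹)
    target ⇌ isomer of the product (K = 1.20, k = 0.00150 min⁻¹)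
    starting material ⇌ dormant form (K = 0.830, k = 0.00740 min⁻¹)
    starting material + dissolved gas → target (k = 0.220 L mol⁻¹ min⁻¹)

**The toll used.** From Friday's to Thursday's the fall is 0.3 points, a toll of 0.0670 on this row. On Monday's that earlier toll asks 0.29 points below Friday's, and the flask stands 0.1 points below. In Thursday's flask the quench ran while protic impurity lasted, 21.5% of its charge at 40.0 min and 3.80% at 80.0 min, with dissolved gas at 0.0456 M and then 0.0474 M. Thursday's books close at 80.0 min with target 41.3%, starting material 32.6%, dormant form 23.3% and isomer of the product 2.77%.

The earlier runs and the new flask are simulated with constants of no real substance, noise included.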